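**Retrosynthetic overview**

1. Number the lactone chain C1 (C=O), C2 (CH2), C3 (ring-fusion CH on the tetrahydrofuran O), C4 (ring-fusion CH on the lactone O), C5 (CH2), C6 (tetrahydrofuran CH) and C7 (benzylic CH carrying Ph and the flavanone 7-oxygen). The strategy rests on the two neighbouring oxygens at C6 (ring ether) and C7 (aryl ether), and on the C6 oxygen being placed to form a five-membered ring with C3, the beta-carbon of the C1–C4 gamma-lactone. A cis C6–C7 oxirane attached through C5 to a C2=C3 butenolide therefore stores both the aryl ether and the cis-fused tetrahydrofuro[3,2-b]furan-2-one.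
2. Final disconnection (two bonds, one pot): ArO–C7 and O(C6)–C3, leading to cis-epoxy butenolide 13 and (2S)-pinocembrin 14.
3. 13 comes from Z-styrenyl butenolide 12 by catalyst-controlled epoxidation. 12 comes from Z-alkenyl oxirane 6 and (phenylthio)acetic acid 7 (C1, C2) via the alpha-phenylthio lactone and sulfoxide elimination. 6 comes from phenylacetylene 1 (C6, C7, Ph) and (R)-epichlorohydrin 2 (C3–C5 and the lactone O).
4. Ring order: gamma-lactone, then its C2=C3 unsaturation, then the oxirane, and last the tetrahydrofuran, which is formed as the oxirane is consumed. Both flavanone rings are purchased.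

Key step: step 8

Assumption: the (R,R)-salen manganese chloride catalyst is taken to attack the Z-styrene of 12 with the facial sense it shows toward cis-beta-methylstyrene, which corresponds to the (2S,3R)-oxirane; this must be verified on the substrate, and the (S,S)-catalyst is used instead if the sense proves reversed.

**Route**

Step 1
Reactants: 1 phenylacetylene; 2 (R)-epichlorohydrin
Product: 4 (R)-1-chloro-5-phenylpent-4-yn-2-ol, via lithium phenylacetylide 3 (not isolated)
Conditions: 1, n-BuLi, THF, −78 °C; BF3·OEt2; then 2, −78 °C; H2O quench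
Reagents that add atoms: none
Why: BF3-promoted alkynyllithium opening of an epoxide (Yamaguchi alkynylation), in which the acetylide attacks the activated oxirane at its unsubstituted CH2 faster than it displaces chloride at −78 °C, so the C–O stereocentre of 2 is carried over unchanged as (R).

Step 2
Reactants: 4 (R)-1-chloro-5-phenylpent-4-yn-2-ol
Product: 5 (2R,4Z)-1-chloro-5-phenylpent-4-en-2-ol
Conditions: H2 (1 atm), Pd/CaCO3 poisoned with Pb(OAc)2 (Lindlar catalyst), quinoline, EtOAc, rt, stopped after 1 equiv of H2
Reagents that add atoms: none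
Why: Lindlar semihydrogenation delivers both hydrogens to one face of the alkyne on the poisoned palladium surface and so should give the Z-alkene, while the alkyl chloride and the alcohol are inert.

Step 3
Reactants: 5 (2R,4Z)-1-chloro-5-phenylpent-4-en-2-ol
Product: 6 (R)-2-[(Z)-3-phenylprop-2-en-1-yl]oxirane
Conditions: NaOH, MeOH, 0 °C to rt
Reagents that add atoms: none
Why: Intramolecular Williamson etherification of the chlorohydrin (3-exo-tet) displaces chloride at the CH2Cl carbon, so the carbinol stereocentre keeps its C–O bond and its (R) configuration.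

Step 4
Reactants: 6 (R)-2-[(Z)-3-phenylprop-2-en-1-yl]oxirane; 7 (phenylthio)acetic acid
Product: 10 (5R)-3-(phenylthio)-5-[(Z)-3-phenylprop-2-en-1-yl]dihydrofuran-2(3H)-one (both C3 epimers), via dilithio (phenylthio)acetate dianion 8 (not isolated), via gamma-hydroxy acid 9 (not isolated)
Conditions: 7, LiN(i-Pr)2 (2.0 equiv, no excess), THF, −78 to 0 °C; 6, 0 °C to rt; aq HCl; then TsOH (cat.), PhMe, 50 °C
Reagents that add atoms: none
Why: Alkylation of the carboxylic acid dianion at the unsubstituted oxirane carbon followed by acid-catalysed gamma-lactonization; the C–O bond of the stereocentre is never broken so it stays (R), and the sulfur-bearing carbon forms as both epimers, which is irrelevant because it becomes sp2 in step 6.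

Step 5
Reactants: 10 (5R)-3-(phenylthio)-5-[(Z)-3-phenylprop-2-en-1-yl]dihydrofuran-2(3H)-one
Product: 11 (5R)-3-(phenylsulfinyl)-5-[(Z)-3-phenylprop-2-en-1-yl]dihydrofuran-2(3H)-one (mixture of sulfoxide diastereomers)
Conditions: NaIO4 (1.05 equiv), MeOH/H2O, 0 °C to rt
Reagents that add atoms: sodium periodate, [Na+].[O-]I(=O)(=O)=O
Why: Periodate oxidation of a sulfide stops at the sulfoxide and does not epoxidise the styrene, so the Z-alkene is preserved.

Step 6
Reactants: 11 (5R)-3-(phenylsulfinyl)-5-[(Z)-3-phenylprop-2-en-1-yl]dihydrofuran-2(3H)-one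
Product: 12 (R)-5-[(Z)-3-phenylprop-2-en-1-yl]furan-2(5H)-one
Conditions: PhMe, CaCO3 (suspended acid scavenger), 110 °C
Reagents that add atoms: none
Why: Thermal syn-elimination of the sulfoxide (sulfoxide pyrolysis): the only beta-hydrogens lie on the ring CH2, so benzenesulfenic acid is lost to give the conjugated C2=C3 butenolide under neutral conditions that should leave the gamma-stereocentre and the Z-alkene untouched.

Step 7
Reactants: 12 (R)-5-[(Z)-3-phenylprop-2-en-1-yl]furan-2(5H)-one
Product: 13 (5R)-5-{[(2S,3R)-3-phenyloxiran-2-yl]methyl}furan-2(5H)-one (cis-epoxide)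
Conditions: (R,R)-[N,N′-bis(3,5-di-tert-butylsalicylidene)-1,2-cyclohexanediaminato]MnCl (5 mol%), mCPBA, NMO, CH2Cl2, −78 °C
Reagents that add atoms: mCPBA (3-chloroperoxybenzoic acid), O=C(OO)c1cccc(Cl)c1
Why: Jacobsen–Katsuki epoxidation, in which the chiral oxo-manganese salen species transfers oxygen to one face of the electron-rich Z-styrene and so sets C6 (S) and C7 (R) under catalyst control, while the low temperature and the N-oxide ligand suppress the stepwise radical collapse that leaks to trans-epoxide and the electron-poor butenolide alkene is not oxidised.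

Step 8
Reactants: 13 (5R)-5-{[(2S,3R)-3-phenyloxiran-2-yl]methyl}furan-2(5H)-one; 14 (2S)-pinocembrin
Product: 16 (3aR,5S,6aR)-5-[(S)-{[(2S)-5-hydroxy-4-oxo-2-phenyl-3,4-dihydro-2H-chromen-7-yl]oxy}(phenyl)methyl]tetrahydrofuro[3,2-b]furan-2(3H)-one (target CNP0152032.1), via ring-opened hydroxy butenolide ether 15 (not isolated)
Conditions: 14 (1.5 equiv), Cs2CO3 (0.3 equiv), DMF, 60 °C; DBU (0.1 equiv), rt, only if 15 persists
Reagents that add atoms: none
Why: Proposed new method: Cs2CO3 ionises only the non-chelated 7-OH of 14 (the 5-OH is held in a hydrogen bond to the C4 ketone), and this phenoxide attacks the benzylic oxirane carbon C7 of 13 in an SN2 reaction, converting the (R)-oxirane carbon into the (S)-aryloxy carbon and leaving the C6 oxygen as an alkoxide of unchanged configuration. That alkoxide adds to the butenolide beta-carbon C3 in a 5-exo-trig oxa-Michael closure that forms the tetrahydrofuran ring, and the lactone enolate is protonated at C2 by free 14, which regenerates phenoxide and keeps the base catalytic. The closest known reaction types are the invertive benzylic opening of 3-aryloxiranes by phenoxides used for aryloxy-phenylpropanols and the base-mediated closure of 5-(2-hydroxyalkyl)butenolides to cis-fused furo[3,2-b]furan-2-ones; their coupling in one pot on a base-sensitive flavanone is what is new. The new stereocentre C3 is set by C4, because the one-carbon tether C5 can deliver the oxygen only to the butenolide face that gives the cis-fused bicycle, and C7 is set by the oxirane configuration through inversion. The step needs attack at C7 instead of C6 (which would end in a pyran-fused isomer by 6-exo closure), and this is favoured by benzylic stabilisation of the SN2 transition state and by the beta-branched, inductively deactivated C6. Phenoxide-level basicity should keep both the flavanone C2 and the lactone-oxygen-bearing C4 from epimerising.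

**Compound list**

1 | phenylacetylene | C#Cc1ccccc1 | starting material
2 | (R)-epichlorohydrin | ClC[C@H]1CO1 | starting material
3 | lithium phenylacetylide | [Li]C#Cc1ccccc1 | intermediate (not isolated)
4 | (R)-1-chloro-5-phenylpent-4-yn-2-ol | ClC[C@H](O)CC#Cc1ccccc1 | intermediate
5 | (2R,4Z)-1-chloro-5-phenylpent-4-en-2-ol | ClC[C@H](O)C/C=C\c1ccccc1 | intermediate
6 | (R)-2-[(Z)-3-phenylprop-2-en-1-yl]oxirane | c1ccccc1/C=C\C[C@@H]1CO1 | intermediate
7 | (phenylthio)acetic acid | OC(=O)CSc1ccccc1 | starting material
8 | dilithio (phenylthio)acetate dianion | [Li+].[Li+].[O-]C(=O)[CH-]Sc1ccccc1 | intermediate (not isolated)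
9 | (4R,6Z)-4-hydroxy-7-phenyl-2-(phenylthio)hept-6-enoic acid (C2 epimers) | OC(=O)C(Sc1ccccc1)C[C@H](O)C/C=C\c1ccccc1 | intermediate (not isolated)
10 | (5R)-3-(phenylthio)-5-[(Z)-3-phenylprop-2-en-1-yl]dihydrofuran-2(3H)-one (C3 epimers) | O=C1C(Sc2ccccc2)C[C@@H](C/C=C\c2ccccc2)O1 | intermediate
11 | (5R)-3-(phenylsulfinyl)-5-[(Z)-3-phenylprop-2-en-1-yl]dihydrofuran-2(3H)-one (diastereomer mixture) | O=C1C(S(=O)c2ccccc2)C[C@@H](C/C=C\c2ccccc2)O1 | intermediate
12 | (R)-5-[(Z)-3-phenylprop-2-en-1-yl]furan-2(5H)-one | O=C1C=C[C@@H](C/C=C\c2ccccc2)O1 | intermediate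
13 | (5R)-5-{[(2S,3R)-3-phenyloxiran-2-yl]methyl}furan-2(5H)-one | O=C1C=C[C@@H](C[C@@H]2O[C@@H]2c2ccccc2)O1 | intermediate
14 | (2S)-pinocembrin, (2S)-5,7-dihydroxy-2-phenylchroman-4-one | O=C1C[C@@H](c2ccccc2)Oc2cc(O)cc(O)c12 | starting material
15 | (5R)-5-[(2S,3S)-2-hydroxy-3-{[(2S)-5-hydroxy-4-oxo-2-phenyl-3,4-dihydro-2H-chromen-7-yl]oxy}-3-phenylpropyl]furan-2(5H)-one | O=C1C=C[C@@H](C[C@H](O)[C@@H](Oc2cc(O)c3c(c2)O[C@H](c2ccccc2)CC3=O)c2ccccc2)O1 | intermediate (not isolated)
16 | (3aR,5S,6aR)-5-[(S)-{[(2S)-5-hydroxy-4-oxo-2-phenyl-3,4-dihydro-2H-chromen-7-yl]oxy}(phenyl)methyl]tetrahydrofuro[3,2-b]furan-2(3H)-one | O=C1C[C@H]2O[C@H]([C@@H](Oc3cc(O)c4c(c3)O[C@H](c3ccccc3)CC4=O)c3ccccc3)C[C@H]2O1 | target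

**Step count and risks**

Total step count: 8. Longest linear sequence: 8 steps (from 1 and 2 to 16).

Steps most likely to fail:

1. Step 8 (proposed new method). The stabilised 7-phenoxide may open the oxirane too slowly, or may attack C6 and then close a pyran by the 6-exo path. Prolonged warming with base may also open the flavanone reversibly to its chalcone and erode its C2 configuration. The fallback uses known reactions only, sets out from 12 and comes back at 16. Catalytic OsO4 with NMO in acetone/water would dihydroxylate the styrene alkene syn and give (5R)-5-[(2S,3R)-2,3-dihydroxy-3-phenylpropyl]furan-2(5H)-one F1 together with its diastereomer (5R)-5-[(2R,3S)-2,3-dihydroxy-3-phenylpropyl]furan-2(5H)-one F2, which is removed by chromatography. Catalytic DBU in CH2Cl2 should then close F1 through its C6 hydroxyl by the 5-exo oxa-Michael addition, expected to outrun the 6-exo path through the benzylic hydroxyl, to give (3aR,5S,6aR)-5-[(R)-hydroxy(phenyl)methyl]tetrahydrofuro[3,2-b]furan-2(3H)-one F3. Mitsunobu etherification of F3 with 14 (PPh3, DIAD, THF, 0 °C to rt) engages the more acidic 7-OH and inverts C7 from (R) to (S), which gives 16 under neutral conditions that do not threaten the flavanone stereocentre.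

2. Step 7. Oxygen transfer may leak to trans-epoxide through bond rotation in the radical intermediate, and facial selectivity may be insufficient if the catalyst and the lactone stereocentre are mismatched. The fallback sets out from 12 and comes back at 13, and moves control from the catalyst to a separation. Dimethyldioxirane in acetone at 0 °C transfers oxygen stereospecifically syn and without leakage to trans-epoxide, and would give 13 together with (5R)-5-{[(2R,3S)-3-phenyloxiran-2-yl]methyl}furan-2(5H)-one F4. The two are diastereomers because of the lactone stereocentre and should be separable by chromatography.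

3. Step 2. Over-reduction to the saturated chain and Z-to-E isomerisation on palladium are the concern, because any E-alkene would travel on as trans-epoxide and emerge as a diastereomer at the C6/C7 pair. The fallback sets out from 2 and comes back at 5, and takes the alkene geometry from a purchased building block instead of making it by hydrogenation. Purchased (Z)-(2-bromovinyl)benzene F5 undergoes bromine–lithium exchange with t-BuLi (2 equiv, Et2O, −78 °C) to give (Z)-(2-phenylvinyl)lithium F6 with retention of geometry. BF3·OEt2-promoted opening of 2 at its CH2 at −78 °C should then deliver 5 directly.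

Further compounds
F1 | step 8 | (5R)-5-[(2S,3R)-2,3-dihydroxy-3-phenylpropyl]furan-2(5H)-one | O=C1C=C[C@@H](C[C@H](O)[C@H](O)c2ccccc2)O1
F2 | step 8 | (5R)-5-[(2R,3S)-2,3-dihydroxy-3-phenylpropyl]furan-2(5H)-one | O=C1C=C[C@@H](C[C@@H](O)[C@@H](O)c2ccccc2)O1
F3 | step 8 | (3aR,5S,6aR)-5-[(R)-hydroxy(phenyl)methyl]tetrahydrofuro[3,2-b]furan-2(3H)-one | O=C1C[C@H]2O[C@H]([C@H](O)c3ccccc3)C[C@H]2O1
F4 | step 7 | (5R)-5-{[(2R,3S)-3-phenyloxiran-2-yl]methyl}furan-2(5H)-one | O=C1C=C[C@@H](C[C@H]2O[C@H]2c2ccccc2)O1
F5 | step 2 | (Z)-(2-bromovinyl)benzene (purchased) | Br/C=C\c1ccccc1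
F6 | step 2 | (Z)-(2-phenylvinyl)lithium | [Li]/C=C\c1ccccc1
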